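**Retrosynthetic overview**
1. Glabrol (16) comes from its bis-MOM ether 15 by a final mild acid deprotection.
2. Key disconnection, C2–C1′: Rh-catalysed enantioselective 1,4-addition of arylboronic acid 14 (C13 fragment) to chromone 9 (C16 fragment); this late coupling sets the only stereocentre (2S).
3. Chromone 9 comes from resorcinol: C-acetylation, O-(1,1-dimethylallyl)ation, Claisen rearrangement to C3, MOM protection, then enaminone formation and ring closure.
4. Boronic acid 14 comes from 4-bromophenol by the same O-(1,1-dimethylallyl)ation/Claisen sequence, MOM protection, then Li–Br exchange and borylation.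
5. Both prenyl groups come from one C5 donor, carbonate 2. Ring order: both benzene rings arrive in the starting materials; the pyranone ring is the only ring built (step 7) and becomes the chromanone in the coupling (step 12).

Assumption: the (S)-atropisomer of the bisphosphine is taken to give the 2S product, by analogy with (S)-BINAP/Rh on cyclic enones. This is from analogy, not a confirmed precedent for this substrate, so the configuration of 15 is checked by chiral HPLC and CD, and the (R)-ligand is used if the sense is reversed.

**Prenyl donor**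

Step 1
Reactants: 1 2-methylbut-3-en-2-ol
Product: 2 methyl 2-methylbut-3-en-2-yl carbonate
Conditions: n-BuLi, THF, −78 → 0 °C; then ClCO2Me
Reagents that add atoms: methyl chloroformate, COC(=O)Cl
Why: Acylation of the lithium tert-alkoxide with a chloroformate gives the tertiary allylic carbonate cleanly.

**Chromone fragment**

Step 2
Reactants: 3 resorcinol
Product: 4 1-(2,4-dihydroxyphenyl)ethanone
Conditions: AcOH, ZnCl2, 140–150 °C
Reagents that add atoms: acetic acid, CC(=O)O
Why: Nencki (Friedel–Crafts) acylation occurs at C4 of resorcinol, para to one OH and ortho to the other.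

Step 3
Reactants: 4 1-(2,4-dihydroxyphenyl)ethanone; 2 methyl 2-methylbut-3-en-2-yl carbonate (1.2 equiv)
Product: 5 1-[2-hydroxy-4-(2-methylbut-3-en-2-yloxy)phenyl]ethanone
Conditions: Pd(PPh3)4 (3 mol %), THF, 0 °C
Reagents that add atoms: none (all atoms from 4 and 2)
Why: Tsuji–Trost O-allylation, in which the free 4-phenoxide attacks the more substituted terminus of the 1,1-dimethylallyl-Pd complex under kinetic control, while the chelated 2-OH does not react.

Step 4
Reactants: 5
Product: 6 1-[2,4-dihydroxy-3-(3-methylbut-2-en-1-yl)phenyl]ethanone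
Conditions: PhNEt2, 140 °C, Ar
Reagents that add atoms: none
Why: Aromatic Claisen [3,3] rearrangement turns the tertiary allyl ether into a linear prenyl group, directed to C3 by bond fixation from the chelated o-hydroxyacetyl unit (minor C5 isomer removed by chromatography).

Step 5
Reactants: 6
Product: 7 1-[2-hydroxy-4-(methoxymethoxy)-3-(3-methylbut-2-en-1-yl)phenyl]ethanone
Conditions: MOMCl (1.2 equiv), K2CO3, acetone, rt
Reagents that add atoms: chloromethyl methyl ether, COCCl
Why: Selective Williamson-type acetalisation of the non-chelated 4-OH; the 2-OH hydrogen-bonded to the ketone is much less nucleophilic.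

Step 6
Reactants: 7
Product: 8 (E)-3-(dimethylamino)-1-[2-hydroxy-4-(methoxymethoxy)-3-(3-methylbut-2-en-1-yl)phenyl]prop-2-en-1-one
Conditions: DMF-DMA, toluene, 90 °C
Reagents that add atoms: N,N-dimethylformamide dimethyl acetal, COC(OC)N(C)C
Why: Enaminone formation by condensation of the methyl ketone with the formamide acetal; neutral conditions leave the MOM and prenyl groups untouched.

Step 7
Reactants: 8
Product: 9 7-(methoxymethoxy)-8-(3-methylbut-2-en-1-yl)-4H-chromen-4-one
Conditions: AcOH (excess), toluene, 60 °C
Reagents that add atoms: none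
Why: Weak-acid-promoted intramolecular addition–elimination (6-endo oxa-Michael, loss of HNMe2) closes the γ-pyranone; AcOH is too weak to cleave the MOM ether or cyclise the prenyl group.

**Arylboronic acid fragment**

Step 8
Reactants: 10 4-bromophenol; 2 methyl 2-methylbut-3-en-2-yl carbonate (1.2 equiv)
Product: 11 1-bromo-4-(2-methylbut-3-en-2-yloxy)benzene
Conditions: Pd(PPh3)4 (3 mol %), THF, 0 °C
Reagents that add atoms: none (all atoms from 10 and 2)
Why: Tsuji–Trost O-allylation at the tertiary terminus; ionisation of the allyl carbonate is far faster than oxidative addition into the electron-rich C–Br bond at 0 °C.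

Step 9
Reactants: 11
Product: 12 4-bromo-2-(3-methylbut-2-en-1-yl)phenol
Conditions: PhNEt2, 140 °C, Ar
Reagents that add atoms: none
Why: Aromatic Claisen rearrangement to either of the two equivalent ortho positions (para is blocked by Br) gives the o-prenylphenol.

Step 10
Reactants: 12
Product: 13 4-bromo-1-(methoxymethoxy)-2-(3-methylbut-2-en-1-yl)benzene
Conditions: MOMCl, i-Pr2NEt, CH2Cl2, 0 °C → rt
Reagents that add atoms: chloromethyl methyl ether, COCCl
Why: Standard MOM protection of the phenol, needed to survive the organolithium step.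

Step 11
Reactants: 13
Product: 14 [4-(methoxymethoxy)-3-(3-methylbut-2-en-1-yl)phenyl]boronic acid
Conditions: n-BuLi, THF, −78 °C; B(OMe)3, −78 °C → rt; aq. NH4Cl
Reagents that add atoms: trimethyl borate, COB(OC)OC (boron); water, O (the two B–OH oxygens)
Why: Li–Br exchange at −78 °C is faster than any deprotonation, and borate trapping followed by mild hydrolysis gives the boronic acid with the MOM group intact.

**Coupling and endgame**

Step 12
Reactants: 9 7-(methoxymethoxy)-8-prenylchromone; 14 arylboronic acid (3 equiv)
Product: 15 (2S)-7-(methoxymethoxy)-2-[4-(methoxymethoxy)-3-(3-methylbut-2-en-1-yl)phenyl]-8-(3-methylbut-2-en-1-yl)chroman-4-one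
Conditions: [Rh(OH)(cod)]2 (2.5 mol %), (S)-MeO-F12-BIPHEP (6 mol %), CH2Cl2/H2O 10:1, 40 °C
Reagents that add atoms: none (all atoms from 9 and 14)
Why: Hayashi–Miyaura asymmetric 1,4-addition, in which the aryl-Rh(I)/chiral bisphosphine complex delivers the aryl group to the Re face of C2 to set 2S; the base-free conditions avoid retro-oxa-Michael ring opening, and the unactivated prenyl alkenes do not insert.

Step 13
Reactants: 15
Product: 16 glabrol, (2S)-7-hydroxy-2-[4-hydroxy-3-(3-methylbut-2-en-1-yl)phenyl]-8-(3-methylbut-2-en-1-yl)chroman-4-one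
Conditions: 3 M aq. HCl/MeOH (1:5), rt → 40 °C, stopped at full conversion
Reagents that add atoms: none
Why: Acid-catalysed acetal hydrolysis removes both MOM groups; flavanones are configurationally stable in mild acid (racemisation needs base-mediated ring opening), so 2S is kept.

**Compound list**
1 | 2-methylbut-3-en-2-ol | C=CC(C)(C)O | starting material
2 | methyl 2-methylbut-3-en-2-yl carbonate | COC(=O)OC(C)(C)C=C | intermediate
3 | resorcinol | Oc1cccc(O)c1 | starting material
4 | 1-(2,4-dihydroxyphenyl)ethanone | CC(=O)c1ccc(O)cc1O | intermediate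
5 | 1-[2-hydroxy-4-(2-methylbut-3-en-2-yloxy)phenyl]ethanone | CC(=O)c1ccc(OC(C)(C)C=C)cc1O | intermediate
6 | 1-[2,4-dihydroxy-3-(3-methylbut-2-en-1-yl)phenyl]ethanone | CC(=O)c1ccc(O)c(CC=C(C)C)c1O | intermediate
7 | 1-[2-hydroxy-4-(methoxymethoxy)-3-(3-methylbut-2-en-1-yl)phenyl]ethanone | CC(=O)c1ccc(OCOC)c(CC=C(C)C)c1O | intermediate
8 | (E)-3-(dimethylamino)-1-[2-hydroxy-4-(methoxymethoxy)-3-(3-methylbut-2-en-1-yl)phenyl]prop-2-en-1-one | CN(C)/C=C/C(=O)c1ccc(OCOC)c(CC=C(C)C)c1O | intermediate
9 | 7-(methoxymethoxy)-8-(3-methylbut-2-en-1-yl)-4H-chromen-4-one | COCOc1ccc2c(=O)ccoc2c1CC=C(C)C | intermediate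
10 | 4-bromophenol | Oc1ccc(Br)cc1 | starting material
11 | 1-bromo-4-(2-methylbut-3-en-2-yloxy)benzene | C=CC(C)(C)Oc1ccc(Br)cc1 | intermediate
12 | 4-bromo-2-(3-methylbut-2-en-1-yl)phenol | CC(C)=CCc1cc(Br)ccc1O | intermediate
13 | 4-bromo-1-(methoxymethoxy)-2-(3-methylbut-2-en-1-yl)benzene | COCOc1ccc(Br)cc1CC=C(C)C | intermediate
14 | [4-(methoxymethoxy)-3-(3-methylbut-2-en-1-yl)phenyl]boronic acid | COCOc1ccc(B(O)O)cc1CC=C(C)C | intermediate
15 | (2S)-7-(methoxymethoxy)-2-[4-(methoxymethoxy)-3-prenylphenyl]-8-prenylchroman-4-one | CC(C)=CCc1cc([C@@H]2CC(=O)c3ccc(OCOC)c(CC=C(C)C)c3O2)ccc1OCOC | intermediate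
16 | glabrol | CC(C)=CCc1cc([C@@H]2CC(=O)c3ccc(O)c(CC=C(C)C)c3O2)ccc1O | target

**Totals**
Total step count: 13.
Longest linear sequence: 8 steps (2 → 3 → 4 → 5 → 6 → 7 → 12 → 13 from resorcinol; equally 1 → 3 → … → 13 from 2-methylbut-3-en-2-ol). The boronic acid arm is 6 steps to the target from 4-bromophenol.

**Three steps most likely to fail, with fallbacks**
1. Step 12. The 7-alkoxy, 8-substituted chromone is a deactivated acceptor, the electron-rich boronic acid can protodeboronate, and the ee and facial sense must be confirmed. Fallback: convert bromide 13 to the aldehyde (n-BuLi, DMF) and condense it with acetophenone 7 (Claisen–Schmidt) to the 2′-hydroxychalcone. Then close the ring by organocatalytic enantioselective oxa-Michael cyclisation, or racemically (NaOAc, EtOH) with preparative chiral-phase separation, before deprotection.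
2. Step 4. The Claisen rearrangement may give C3/C5 mixtures or fragment with loss of isoprene. Fallback: iodinate 4 selectively at C3 (I2/HIO3), bis-MOM protect, and install the prenyl group by Pd-catalysed Suzuki–Miyaura coupling with prenyl-Bpin; then cleave the carbonyl-flanked 2-OMOM selectively to rejoin the route at 7.
3. Step 13. The o-prenylphenols can cyclise to 2,2-dimethylchromans or add HCl/MeOH under acid. Fallback: change the protecting-group strategy to silyl ethers (TBSCl in steps 5 and 10 in place of MOMCl) and finish with buffered fluoride (HF·pyridine or TBAF/AcOH), so no protic acid is used at the end.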